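**Retrosynthetic overview**
- The acrylic acid comes from an isopropenyl group (SeO2, then Pinnick). Ring D comes from an oxa-Michael addition of the C18 hydroxyl (unmasked by Tamao oxidation) onto the ring-C enone.
- Rings A and B are closed in one flask: a Lewis-acid ene cyclisation of an acyclic 2-substituted acrylate with a prenyl terminus sets C8 and C4 and makes the isopropenyl group, then lactonisation follows.
- The quaternary C13 comes from an anti-selective hydroxymethylation. C19 and the C13–C7 bond come from one three-component union: asymmetric Cu-catalysed addition of a silylmethyl Grignard to 4,4-dimethylcyclohexadienone, then SN2′ capture of the enolate by a Baylis–Hillman bromide.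
- Ring order: C (from the bought enone) → A + B (key step) → D.

Atom labels used throughout follow the backbone atoms in SMILES order: C1 (=CH2), C2, C3 (CO2H), C4–C9 (cyclohexane; C4 bears C2, C7 bears C13, C8 bears C10), C10 (lactone C=O), O11, C12 (OCH2), C13 (spiro C), C14 (C=O), C15, C16 (CH–O), O17, C18 (OCH2), C19 (CH), C20 (CMe2).

Assumption: the SMILES defines the target as 4R,7R,8S,13S,16S,19S in these labels; the ligand in step 5 is taken to give (R)-C19 in 10, and its enantiomer is used if the first run shows the opposite sense.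

**Step 1**
Reactants: 1 2-methylbut-3-en-2-ol; 2 ethyl vinyl ether
Product: 4 5-methylhex-4-enal, via allyl vinyl ether 3 (not isolated)
Conditions: H3PO4 (cat.), neat, 125 °C, sealed tube
Reagents that add atoms: none
Why: Acid-catalysed transetherification gives allyl vinyl ether 3, which undergoes a chair Claisen rearrangement to the γ,δ-unsaturated aldehyde; no stereocentre is formed.

**Step 2**
Reactants: 4 5-methylhex-4-enal; 5 methyl acrylate
Product: 6 methyl (±)-3-hydroxy-7-methyl-2-methylideneoct-6-enoate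
Conditions: DABCO (0.3 equiv), neat, 23 °C, 5–7 d
Reagents that add atoms: none
Why: Morita–Baylis–Hillman reaction of the aldehyde with the DABCO–acrylate zwitterion gives the racemic allylic alcohol, whose stereocentre is erased in step 3.

**Step 3**
Reactants: 6 methyl (±)-3-hydroxy-7-methyl-2-methylideneoct-6-enoate
Product: 7 methyl (2Z)-2-(bromomethyl)-7-methylocta-2,6-dienoate
Conditions: NBS, Me2S, CH2Cl2, 0 → 23 °C
Reagents that add atoms: N-bromosuccinimide, O=C1CCC(=O)N1Br
Why: Corey–Kim-type activation of the alcohol as an alkoxysulfonium ion and SN2′ attack of bromide gives the conjugated primary allylic bromide, the Z isomer (chain cis to CH2Br) being the favoured trisubstituted enoate.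

**Step 4**
Reactants: 8 4,4-dimethylcyclohex-2-en-1-one
Product: 9 4,4-dimethylcyclohexa-2,5-dien-1-one
Conditions: DDQ, 1,4-dioxane, reflux
Reagents that add atoms: none
Why: DDQ dehydrogenation (hydride abstraction from the dienol, then proton loss) introduces the second enone double bond; the product is achiral.

**Step 5**
Reactants: 9 4,4-dimethylcyclohexa-2,5-dien-1-one; 7 methyl (2Z)-2-(bromomethyl)-7-methylocta-2,6-dienoate
Product: 12 methyl (3S)-3-[(1R,6R)-6-{[dimethyl(propan-2-yloxy)silyl]methyl}-5,5-dimethyl-2-oxocyclohex-3-en-1-yl]-7-methyl-2-methylideneoct-6-enoate, via magnesium dienolate 10 (not isolated), via DABCO allyl ammonium salt 11 (not isolated)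
Conditions: (i-PrO)Me2SiCH2MgCl (from ClCH2SiMe2(Oi-Pr) + Mg), CuBr·SMe2 (5 mol %), (R,S)-Josiphos (6 mol %), t-BuOMe, −78 °C; then 11 (7 + DABCO, THF/DMF, 23 °C), −78 → 0 °C
Reagents that add atoms: [dimethyl(propan-2-yloxy)silyl]methylmagnesium chloride, CC(C)O[Si](C)(C)C[Mg]Cl
Why: Proposed new method: Cu/Josiphos-catalysed conjugate addition of the Tamao hydroxymethyl-anion Grignard desymmetrises dienone 9 and sets C19 (R), and the magnesium dienolate 10 then adds, anti to the new CH2Si group and through a Mg-chelated closed transition state (ester beside the enolate oxygen, C7–H under the ring, alkyl chain outward), to the enoate β-carbon of ammonium salt 11 with loss of DABCO (SN2′, direct SN2 at the CH2–N+ carbon being blocked), which sets C7 (S) and leaves the 2-substituted acrylate; the closest known reaction types are Feringa–Minnaard Cu-catalysed asymmetric Grignard conjugate additions with enolate trapping and SN2′ substitutions of DABCO salts of Baylis–Hillman bromides.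

**Step 6**
Reactants: 12 methyl (3S)-3-[(1R,6R)-6-{[dimethyl(propan-2-yloxy)silyl]methyl}-5,5-dimethyl-2-oxocyclohex-3-en-1-yl]-7-methyl-2-methylideneoct-6-enoate
Product: 15 methyl (3S)-3-[(1S,6S)-6-{[dimethyl(propan-2-yloxy)silyl]methyl}-5,5-dimethyl-2-oxo-1-{[(triethylsilyl)oxy]methyl}cyclohex-3-en-1-yl]-7-methyl-2-methylideneoct-6-enoate, via lithium dienolate 13 (not isolated), via lithium aldolate 14 (not isolated)
Conditions: LiHMDS, THF, −78 °C; CH2O (gas from cracked paraformaldehyde), −78 °C; TESOTf, −78 → −40 °C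
Reagents that add atoms: formaldehyde, C=O; triethylsilyl trifluoromethanesulfonate, CC[Si](CC)(CC)OS(=O)(=O)C(F)(F)F
Why: Enolisation is regiospecific (C13–H is the only α-hydrogen) and the formaldehyde aldol occurs anti to the CH2Si group on C19 (held pseudo-axial by A1,2 strain with the C7 branch), which sets the quaternary C13 (S) with C12 trans and C7 cis to C18; cold silylation stops retro-aldol and premature lactonisation.

**Step 7 (key step)**
Reactants: 15 methyl (3S)-3-[(1S,6S)-6-{[dimethyl(propan-2-yloxy)silyl]methyl}-5,5-dimethyl-2-oxo-1-{[(triethylsilyl)oxy]methyl}cyclohex-3-en-1-yl]-7-methyl-2-methylideneoct-6-enoate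
Product: 18 (4S,4aR,6'S,7R,8aS)-6'-{[dimethyl(propan-2-yloxy)silyl]methyl}-5',5'-dimethyl-7-(prop-1-en-2-yl)-4a,5,6,7,8,8a-hexahydrospiro[isochromene-4,1'-cyclohex[3]ene]-1,2'(3H)-dione, via ene adduct 16 (not isolated), via hydroxy ester 17 (not isolated)
Conditions: Me2AlCl (3 equiv), CH2Cl2, −78 → 0 °C; then i-PrOH, CSA (0.2 equiv), 23 °C, same flask
Reagents that add atoms: none
Why: Proposed new method: Me2AlCl activates the acrylate of 15 so that C4 of the trisubstituted alkene attacks C9 in a chair-like type-I intramolecular ene transition state in which A1,2 strain keeps C7–H in the plane of the ester and the bulky C13 pseudo-axial while a methyl hydrogen passes suprafacially to C8, which sets C8 (S) and C4 (R), creates the isopropenyl group and places the ester cis to the C13 branch, so that acid-mediated loss of the TES group and lactonisation then close ring B in the same flask; the closest known reaction types are Snider-type alkylaluminium-halide-promoted intramolecular ene cyclisations of 2-substituted acrylates and the citronellal-to-isopulegol cyclisation.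

**Step 8**
Reactants: 18 (4S,4aR,6'S,7R,8aS)-6'-{[dimethyl(propan-2-yloxy)silyl]methyl}-5',5'-dimethyl-7-(prop-1-en-2-yl)-4a,5,6,7,8,8a-hexahydrospiro[isochromene-4,1'-cyclohex[3]ene]-1,2'(3H)-dione
Product: 20 isopropenyl tetracycle (target skeleton with CH3 as C3; 4R,7R,8S,13S,16S,19S), via hydroxy enone 19 (not isolated)
Conditions: 30% H2O2, KF, KHCO3, THF/MeOH, 23 → 40 °C
Reagents that add atoms: hydrogen peroxide, OO
Why: Tamao–Kumada oxidation turns the C18–Si bond into C18–OH, and the hydroxymethyl group then adds to C16 of the enone in a 5-exo oxa-Michael reaction whose bridge geometry forces the C16 (S) configuration.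

**Step 9**
Reactants: 20 isopropenyl tetracycle (target skeleton with CH3 as C3)
Product: 22 enal (target skeleton with CHO as C3; 4R,7R,8S,13S,16S,19S), via allylic alcohol 21 (not isolated)
Conditions: SeO2 (0.5 equiv), t-BuOOH (4 equiv), CH2Cl2, 23 °C
Reagents that add atoms: tert-butyl hydroperoxide, CC(C)(C)OO
Why: Selenium dioxide allylic oxidation (ene reaction, then [2,3]-sigmatropic shift) attacks the methyl group of the 1,1-disubstituted alkene in preference to the ring CH, and the peroxide carries the allylic alcohol on to the 2-substituted acrolein; no stereocentre is touched.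

**Step 10**
Reactants: 22 enal (target skeleton with CHO as C3)
Product: 23 2-[(4R,7R,8S,13S,16S,19S)-target skeleton]prop-2-enoic acid (CNP0268721.1)
Conditions: NaClO2, NaH2PO4, 2-methylbut-2-ene, t-BuOH/H2O, 23 °C
Reagents that add atoms: sodium chlorite, [Na+].[O-]Cl=O
Why: Pinnick (Lindgren) oxidation converts the enal into the acrylic acid without touching the alkene, the ketone, the lactone, the ether or any stereocentre.

**Compound list**
1 | 2-methylbut-3-en-2-ol | CC(C)(O)C=C | starting material
2 | ethyl vinyl ether | CCOC=C | starting material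
3 | 3-(ethenyloxy)-3-methylbut-1-ene | C=COC(C)(C)C=C | intermediate
4 | 5-methylhex-4-enal | CC(C)=CCCC=O | intermediate
5 | methyl acrylate | COC(=O)C=C | starting material
6 | methyl (±)-3-hydroxy-7-methyl-2-methylideneoct-6-enoate | COC(=O)C(=C)C(O)CCC=C(C)C | intermediate
7 | methyl (2Z)-2-(bromomethyl)-7-methylocta-2,6-dienoate | BrC/C(C(=O)OC)=C\CCC=C(C)C | intermediate
8 | 4,4-dimethylcyclohex-2-en-1-one | CC1(C)CCC(=O)C=C1 | starting material
9 | 4,4-dimethylcyclohexa-2,5-dien-1-one | CC1(C)C=CC(=O)C=C1 | intermediate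
10 | chloromagnesium (3R)-3-{[dimethyl(propan-2-yloxy)silyl]methyl}-4,4-dimethylcyclohexa-1,5-dien-1-olate | Cl[Mg]OC1=C[C@@H](C[Si](C)(C)OC(C)C)C(C)(C)C=C1 | intermediate
11 | 1-[(2E)-2-(methoxycarbonyl)-7-methylocta-2,6-dien-1-yl]-1,4-diazabicyclo[2.2.2]octan-1-ium bromide | [N+]12(CCN(CC1)CC2)C/C(C(=O)OC)=C\CCC=C(C)C.[Br-] | intermediate
12 | methyl (3S)-3-[(1R,6R)-6-{[dimethyl(propan-2-yloxy)silyl]methyl}-5,5-dimethyl-2-oxocyclohex-3-en-1-yl]-7-methyl-2-methylideneoct-6-enoate | CC(C)=CCC[C@H](C(=C)C(=O)OC)[C@H]1C(=O)C=CC(C)(C)[C@@H]1C[Si](C)(C)OC(C)C | intermediate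
13 | lithium dienolate of 12 (C13=C14–OLi) | CC(C)=CCC[C@H](C(=C)C(=O)OC)C1=C(O[Li])C=CC(C)(C)[C@@H]1C[Si](C)(C)OC(C)C | intermediate
14 | lithium aldolate (15 with OLi in place of OSiEt3) | CC(C)=CCC[C@H](C(=C)C(=O)OC)[C@]1(CO[Li])C(=O)C=CC(C)(C)[C@@H]1C[Si](C)(C)OC(C)C | intermediate
15 | methyl (3S)-3-[(1S,6S)-6-{[dimethyl(propan-2-yloxy)silyl]methyl}-5,5-dimethyl-2-oxo-1-{[(triethylsilyl)oxy]methyl}cyclohex-3-en-1-yl]-7-methyl-2-methylideneoct-6-enoate | CC(C)=CCC[C@H](C(=C)C(=O)OC)[C@]1(CO[Si](CC)(CC)CC)C(=O)C=CC(C)(C)[C@@H]1C[Si](C)(C)OC(C)C | intermediate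
16 | methyl (1S,2R,5R)-2-[(1S,6S)-6-{[dimethyl(propan-2-yloxy)silyl]methyl}-5,5-dimethyl-2-oxo-1-{[(triethylsilyl)oxy]methyl}cyclohex-3-en-1-yl]-5-(prop-1-en-2-yl)cyclohexane-1-carboxylate | C=C(C)[C@@H]1CC[C@H]([C@H](C1)C(=O)OC)[C@]1(CO[Si](CC)(CC)CC)C(=O)C=CC(C)(C)[C@@H]1C[Si](C)(C)OC(C)C | intermediate
17 | methyl (1S,2R,5R)-2-[(1S,6S)-6-{[dimethyl(propan-2-yloxy)silyl]methyl}-1-(hydroxymethyl)-5,5-dimethyl-2-oxocyclohex-3-en-1-yl]-5-(prop-1-en-2-yl)cyclohexane-1-carboxylate | C=C(C)[C@@H]1CC[C@H]([C@H](C1)C(=O)OC)[C@]1(CO)C(=O)C=CC(C)(C)[C@@H]1C[Si](C)(C)OC(C)C | intermediate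
18 | (4S,4aR,6'S,7R,8aS)-6'-{[dimethyl(propan-2-yloxy)silyl]methyl}-5',5'-dimethyl-7-(prop-1-en-2-yl)-4a,5,6,7,8,8a-hexahydrospiro[isochromene-4,1'-cyclohex[3]ene]-1,2'(3H)-dione (cis-fused lactone) | C=C(C)[C@@H]1CC[C@@H]2[C@H](C1)C(=O)OC[C@]21C(=O)C=CC(C)(C)[C@@H]1C[Si](C)(C)OC(C)C | intermediate
19 | hydroxy enone (18 with CH2OH on C19 in place of the silylmethyl group; 4R,7R,8S,13S,19S) | C=C(C)[C@@H]1CC[C@@H]2[C@H](C1)C(=O)OC[C@]21C(=O)C=CC(C)(C)[C@@H]1CO | intermediate
20 | isopropenyl tetracycle (target with CH3 as C3; 4R,7R,8S,13S,16S,19S) | C=C(C)[C@@H]1CC[C@@H]2[C@H](C1)C(=O)OC[C@]21C(=O)C[C@@H]2OC[C@H]1C2(C)C | intermediate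
21 | allylic alcohol (target with CH2OH as C3) | C=C(CO)[C@@H]1CC[C@@H]2[C@H](C1)C(=O)OC[C@]21C(=O)C[C@@H]2OC[C@H]1C2(C)C | intermediate
22 | enal (target with CHO as C3) | C=C(C=O)[C@@H]1CC[C@@H]2[C@H](C1)C(=O)OC[C@]21C(=O)C[C@@H]2OC[C@H]1C2(C)C | intermediate
23 | CNP0268721.1 (4R,7R,8S,13S,16S,19S) | C=C(C(=O)O)[C@@H]1CC[C@@H]2[C@H](C1)C(=O)OC[C@]21C(=O)C[C@@H]2OC[C@H]1C2(C)C | target

**Totals**
Total step count: 10. Longest linear sequence: 9 (steps 1–3, then 5–10); the other branch is step 4, then 5–10.

**Steps most likely to fail, with fallbacks**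

Step 5. The risks are the ligand's sense and level of induction with a silylmethyl Grignard, SN2′ versus SN2 capture of the enolate, and the diastereoselectivity at C7. The fallback sets out from 9 (with 4) and builds the acrylate by a different bond logic. Run the same Cu-catalysed addition to 9 but quench with TMSCl to isolate the trimethylsilyl dienol ether F1. Condense 4 with Meldrum's acid (piperidinium acetate) to the alkylidene Meldrum's acid F2. A Mukaiyama–Michael addition of F1 to F2 (CH2Cl2, −78 °C) gives the 5-monoalkyl Meldrum's acid adduct F3. Heating F3 with Eschenmoser's salt in methanol (Mannich reaction, methanolysis, decarboxylation, loss of dimethylamine) gives the 2-substituted methyl acrylate, and the route is rejoined at 12.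

Step 6. The risks are enolisation and aldol at a very crowded tertiary carbon, retro-aldol, and the free alkoxide closing the lactone too early. The fallback sets out from 12 and replaces the basic enolate aldol by a Lewis-acid aldol in water. TMSOTf/Et3N converts 12 into the trimethylsilyl dienol ether F4. Aqueous formaldehyde with Sc(OTf)3 (Kobayashi hydroxymethylation) gives the free hydroxymethyl ketone F5, which is kept cold and silylated at once (TESCl, imidazole). The route is rejoined at 15.

Step 7. The risks are competing HCl addition or isomerisation at the tertiary cation, the ketone or enone acting as a second Lewis-acid site, and the order of events. If the lactone closes before the ene reaction, ring B forces C13 into the plane of the ester and the wrong (trans-fused, axial isopropenyl) isomer is expected, which is why the alcohol is carried as its TES ether. The fallback sets out from 12 and reverses the order: ring A first, quaternary centre second. Me2AlCl cyclises the less hindered 12 to the cyclohexane ester F6 under the same A1,2-strain control. LiHMDS, CH2O and TESOTf then build C13 anti to the CH2Si group. The route is rejoined at 16, which is lactonised with i-PrOH/CSA to 18.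

**Further compounds**
F1 | step 5 | {[(3R)-3-{[dimethyl(propan-2-yloxy)silyl]methyl}-4,4-dimethylcyclohexa-1,5-dien-1-yl]oxy}trimethylsilane | C[Si](C)(C)OC1=C[C@@H](C[Si](C)(C)OC(C)C)C(C)(C)C=C1
F2 | step 5 | 2,2-dimethyl-5-(5-methylhex-4-en-1-ylidene)-1,3-dioxane-4,6-dione | CC(C)=CCCC=C1C(=O)OC(C)(C)OC1=O
F3 | step 5 | 5-{(1S)-1-[(1R,6R)-6-{[dimethyl(propan-2-yloxy)silyl]methyl}-5,5-dimethyl-2-oxocyclohex-3-en-1-yl]-5-methylhex-4-en-1-yl}-2,2-dimethyl-1,3-dioxane-4,6-dione | CC(C)=CCC[C@H](C1C(=O)OC(C)(C)OC1=O)[C@H]1C(=O)C=CC(C)(C)[C@@H]1C[Si](C)(C)OC(C)C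
F4 | step 6 | methyl (3S)-3-[(6S)-6-{[dimethyl(propan-2-yloxy)silyl]methyl}-5,5-dimethyl-2-[(trimethylsilyl)oxy]cyclohexa-1,3-dien-1-yl]-7-methyl-2-methylideneoct-6-enoate | CC(C)=CCC[C@H](C(=C)C(=O)OC)C1=C(O[Si](C)(C)C)C=CC(C)(C)[C@@H]1C[Si](C)(C)OC(C)C
F5 | step 6 | methyl (3S)-3-[(1S,6S)-6-{[dimethyl(propan-2-yloxy)silyl]methyl}-1-(hydroxymethyl)-5,5-dimethyl-2-oxocyclohex-3-en-1-yl]-7-methyl-2-methylideneoct-6-enoate | CC(C)=CCC[C@H](C(=C)C(=O)OC)[C@]1(CO)C(=O)C=CC(C)(C)[C@@H]1C[Si](C)(C)OC(C)C
F6 | step 7 | methyl (1S,2S,5R)-2-[(1R,6R)-6-{[dimethyl(propan-2-yloxy)silyl]methyl}-5,5-dimethyl-2-oxocyclohex-3-en-1-yl]-5-(prop-1-en-2-yl)cyclohexane-1-carboxylate | C=C(C)[C@@H]1CC[C@H]([C@H](C1)C(=O)OC)[C@H]1C(=O)C=CC(C)(C)[C@@H]1C[Si](C)(C)OC(C)C
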